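**Strategy.** Ring numbering: C1 = CH–OAc, C2=C3, C6 carries C15 (CMe2OH), C8=C9, C12–C13 oxirane, C14. The 14-membered carbocycle is disconnected at C10–C11. The oxirane is traced to a C12 ketone whose neighbour C13 is fully substituted, so the C11 methyl is the only enolisable site; its potassium enolate displaces the (Z)-allylic bromide at C10 and forms the ring in one operation without touching the C2=C3 and C8=C9 olefins or the C1, C6 and C13 centres. The precursor is an acyclic methyl ketone with the C1/C13 diol as a 1,3-dioxane acetonide, a silylated C15 hydroxyl and the C10 bromide, built from (R)-α-terpineol and (R)-citramalic acid.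

Key step: step 17

Remark: the target is (1R,6R,12S,13R) with 2E, 8Z and C11/C14 cis on the oxirane, so the carbinol closed onto C13 must be 12R (closure inverts C12); C15–OH is carried as a TBS ether (TBS = tert-butyldimethylsilyl) so that the primary C10 silyl ether can be removed selectively, and (R)-citramalic acid is taken as a commercial chiral-pool material.

Step 1
Reactants: 1 (R)-α-terpineol
Product: 2 terpineol TBS ether
Conditions: TBSOTf, 2,6-lutidine, CH2Cl2, 0 °C → rt
Reagents that add atoms: tert-butyldimethylsilyl trifluoromethanesulfonate, CC(C)(C)[Si](C)(C)OS(=O)(=O)C(F)(F)F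
Why: Silylation of a tertiary alcohol with a silyl triflate and a hindered pyridine base is routine and blocks the hydroxyl that would otherwise trap the C8 aldehyde of step 2 as a lactol, the C6 centre being that of the starting material.

Step 2
Reactants: 2 terpineol TBS ether
Product: 4 keto aldehyde, via secondary ozonide 3 (not isolated)
Conditions: O3, CH2Cl2, −78 °C; then PPh3, −78 °C → rt
Reagents that add atoms: ozone, [O-][O+]=O
Why: Ozonolysis with reductive work-up cleaves the only olefin into the C3 methyl ketone and the C8 aldehyde without affecting the silyl ether or the remote stereocentre.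

Step 3
Reactants: 4 keto aldehyde; 5 ethyl 2-[bis(2,2,2-trifluoroethoxy)phosphoryl]propanoate
Product: 6 keto (Z)-enoate
Conditions: 5, KN(SiMe3)2, 18-crown-6, THF, −78 °C; then 4
Reagents that add atoms: none
Why: Still–Gennari olefination, in which the electron-poor phosphonate anion reacts with the aldehyde far faster than with the methyl ketone and the fast, irreversible collapse of the initial adduct under dissociating conditions gives the Z-trisubstituted C8=C9 enoate.

Step 4
Reactants: 6 keto (Z)-enoate
Product: 7 diol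
Conditions: i-Bu2AlH, CH2Cl2, −78 → 0 °C
Reagents that add atoms: none
Why: Hydride reduction with i-Bu2AlH converts the enoate 1,2-selectively into the Z-allylic alcohol without olefin isomerisation and reduces the ketone to a carbinol whose configuration is irrelevant because it is re-oxidised in step 6.

Step 5
Reactants: 7 diol
Product: 8 C10 silyl ether alcohol
Conditions: TBSCl, imidazole, CH2Cl2, −20 → 0 °C
Reagents that add atoms: tert-butyldimethylsilyl chloride, CC(C)(C)[Si](C)(C)Cl
Why: Silyl chloride/imidazole silylation distinguishes the unhindered primary allylic hydroxyl from the secondary one on steric grounds.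

Step 6
Reactants: 8 C10 silyl ether alcohol
Product: 9 methyl ketone
Conditions: Dess–Martin periodinane, CH2Cl2, 0 °C → rt
Reagents that add atoms: none
Why: Dess–Martin oxidation returns the secondary carbinol to the C3 methyl ketone under conditions mild enough for both silyl ethers and the Z-olefin.

Step 7
Reactants: 9 methyl ketone
Product: 11 terminal alkyne, via enol diethyl phosphate 10 (not isolated)
Conditions: LiN(i-Pr)2, THF, −78 °C; ClP(O)(OEt)2; then LiN(i-Pr)2 (2.3 equiv), −78 °C → rt
Reagents that add atoms: none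
Why: Kinetic deprotonation on the methyl side, O-phosphorylation and base-induced elimination of the 1-alkenyl phosphate is the standard conversion of a methyl ketone into a terminal alkyne (enol phosphate elimination), so the former ketone carbon becomes C3 and the former methyl carbon C2.

Step 8
Reactants: 11 terminal alkyne
Product: 13 (E)-alkenyl iodide, via alkenyldimethylalane 12 (not isolated)
Conditions: Me3Al, Cp2ZrCl2 (25 mol%), CH2Cl2, 0 °C → rt; then I2, THF, −30 °C
Reagents that add atoms: trimethylaluminium, C[Al](C)C; iodine, II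
Why: Cp2ZrCl2-catalysed carboalumination (Negishi) adds methyl and aluminium syn across the alkyne with the metal at the terminus, and iodinolysis with retention gives the E-iodide that fixes the C2=C3 geometry.

Step 9
Reactants: 14 (R)-citramalic acid
Product: 15 dioxolanone acid
Conditions: 2,2-dimethoxypropane, TsOH (cat.), rt
Reagents that add atoms: 2,2-dimethoxypropane, COC(C)(C)OC
Why: Acid-catalysed acetonide formation engages the α-hydroxy acid as a five-membered dioxolanone and leaves the β-carboxyl (future C1) free, the quaternary C13 centre coming unchanged from the chiral pool.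

Step 10
Reactants: 13 (E)-alkenyl iodide; 15 dioxolanone acid
Product: 19 enone, via acid chloride 16 (not isolated), via alkenyllithium 17 (not isolated), via alkenylzinc chloride 18 (not isolated)
Conditions: 15, (COCl)2, DMF (cat.), CH2Cl2, 0 °C → rt, evaporate; 13, t-BuLi, Et2O, −78 °C, then ZnCl2, THF, −78 → 0 °C; then 16, Pd(PPh3)4 (5 mol%), THF, 0 °C → rt
Reagents that add atoms: none
Why: Negishi acylation, in which the alkenylzinc chloride formed with retention by lithium–iodine exchange and transmetalation couples with the acid chloride under Pd(PPh3)4 (zerovalent palladium) catalysis to give the E-enone and the far less reactive dioxolanone carbonyl is left alone.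

Step 11
Reactants: 19 enone
Product: 20 (1R)-allylic alcohol
Conditions: (S)-2-methyl-CBS-oxazaborolidine (0.3 equiv), catecholborane, toluene, −78 °C
Reagents that add atoms: none
Why: Corey–Bakshi–Shibata reduction, in which the (S)-oxazaborolidine treats the alkenyl branch as the large substituent and delivers hydride 1,2 to give the (1R)-carbinol under catalyst control, so the C1 configuration does not depend on the remote quaternary C13.

Step 12
Reactants: 20 (1R)-allylic alcohol
Product: 21 dihydroxy Weinreb amide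
Conditions: MeNH(OMe)·HCl, i-PrMgCl, THF, −20 °C; then 20, −20 → 0 °C
Reagents that add atoms: N,O-dimethylhydroxylamine hydrochloride, CNOC.Cl
Why: Aminolysis of the activated dioxolanone (or of the γ-lactone that may arise from it by acyl transfer to the C1 alkoxide) by the magnesium amide gives the C12 Weinreb amide and releases acetone and the tertiary C13 hydroxyl without breaking any bond to a stereocentre.

Step 13
Reactants: 21 dihydroxy Weinreb amide
Product: 22 acetonide Weinreb amide
Conditions: 2-methoxypropene, PPTS (cat.), CH2Cl2, 0 °C → rt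
Reagents that add atoms: 2-methoxypropene, COC(C)=C
Why: Acid-catalysed ketalisation ties the C1 and C13 hydroxyls into a 1,3-dioxane, a base-stable protection of both oxygens that cannot migrate or eliminate in the enolate chemistry to come.

Step 14
Reactants: 22 acetonide Weinreb amide
Product: 23 acetonide methyl ketone
Conditions: MeMgBr, THF, 0 °C
Reagents that add atoms: methylmagnesium bromide, C[Mg]Br
Why: Weinreb ketone synthesis, in which the chelated tetrahedral adduct resists a second addition and collapses on work-up to the C12 methyl ketone (C11 introduced), the neighbouring C13 being quaternary and not epimerisable.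

Step 15
Reactants: 23 acetonide methyl ketone
Product: 24 allylic alcohol
Conditions: HF·pyridine, pyridine, THF, 0 °C
Reagents that add atoms: none
Why: Buffered fluoride cleaves the unhindered primary allylic silyl ether much faster than the tertiary one, and the acetonide and ketone are inert to these conditions (selective desilylation).

Step 16
Reactants: 24 allylic alcohol
Product: 25 (Z)-allylic bromide (cyclisation precursor)
Conditions: CBr4, PPh3, 2,6-lutidine, CH2Cl2, −20 °C
Reagents that add atoms: carbon tetrabromide, BrC(Br)(Br)Br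
Why: Appel bromination of a primary allylic alcohol proceeds by SN2 displacement of the oxyphosphonium ion at low temperature, which keeps the Z geometry and avoids allylic transposition.

Step 17
Reactants: 25 (Z)-allylic bromide
Product: 27 macrocyclic ketone, via potassium enolate 26 (not isolated)
Conditions: KN(SiMe3)2 (1.5 equiv), THF, 0 °C; 25 added by syringe pump over 10 h (final 2 mM)
Reagents that add atoms: none
Why: KN(SiMe3)2 removes a proton from the C11 methyl group, the only position α to the C12 carbonyl that carries hydrogen because C13 is quaternary, and the potassium enolate attacks the primary allylic carbon C10 in an SN2 displacement of bromide, forming the C10–C11 bond. The closest known reaction type is the high-dilution intramolecular alkylation of a ketone enolate by an allylic halide used to close macrocarbocycles. The 14-membered ring closes in the exo-tet mode (both enolate carbons end up in the ring, a 14-enolendo-exo-tet closure), which has none of the angle constraints that hinder small-ring enolendo alkylations. No stereocentre is created; C1, C6 and C13 are not involved and the Z geometry of C8=C9 is kept because bromide leaves from C10 without allylic shift. The step needs C- over O-alkylation and SN2 over SN2′, secured by the soft, unhindered primary allylic bromide and the hindered trisubstituted C8 terminus, and ring closure over oligomerisation, secured by slow addition into excess base so that each enolate forms at very low concentration. The dioxane acetonide protects both oxygens with a group that cannot migrate to the enolate oxygen or be eliminated and limits the rotamers of the C1–C14–C13 segment.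

Step 18
Reactants: 27 macrocyclic ketone
Product: 28 (12R)-alcohol
Conditions: (S)-2-methyl-CBS-oxazaborolidine (0.5 equiv), catecholborane, toluene, −40 → −20 °C
Reagents that add atoms: none
Why: Corey–Bakshi–Shibata reduction, in which the fully substituted C13 is the large and the C11 methylene the small ketone substituent so that the (S)-catalyst gives 12R, the same face that the Felkin–Anh polar model predicts for a non-chelating reductant (C13–O anti to hydride, attack past the methyl group), so catalyst and substrate bias should reinforce each other.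

Step 19
Reactants: 28 (12R)-alcohol
Product: 29 (12R)-mesylate
Conditions: MsCl, Et3N, CH2Cl2, 0 °C
Reagents that add atoms: methanesulfonyl chloride, CS(=O)(=O)Cl
Why: Sulfonylation through the sulfene pathway is fast even for a hindered secondary alcohol and occurs with retention at C12, the only free hydroxyl in the molecule.

Step 20
Reactants: 29 (12R)-mesylate
Product: 30 triol mesylate
Conditions: 48% aq. HF, MeCN, 0 °C → rt
Reagents that add atoms: none
Why: Aqueous HF hydrolyses the acetonide and cleaves the tertiary silyl ether in one operation while the secondary mesylate, which has no basic neighbour to displace it under acidic conditions, survives (acidic global deprotection).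

Step 21
Reactants: 30 triol mesylate
Product: 31 C1 acetate
Conditions: Ac2O, pyridine, DMAP (cat.), CH2Cl2, 0 °C
Reagents that add atoms: acetic anhydride, CC(=O)OC(C)=O
Why: Acylation is selective for the only secondary hydroxyl (allylic C1–OH), since the tertiary hydroxyls at C13 and C15 do not acylate under these mild conditions.

Step 22
Reactants: 31 C1 acetate
Product: 32 target CNP0254503.2
Conditions: NaH, THF, 0 °C → rt
Reagents that add atoms: none
Why: Intramolecular Williamson etherification, in which the C13 alkoxide displaces the adjacent mesylate in a 3-exo-tet closure with inversion at C12, converting 12R into the 12S oxirane carbon with C11 and C14 cis while C13 (R) keeps its configuration.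

**Compound list** (TBSO = tert-butyldimethylsilyloxy)

1 | (R)-α-terpineol, 2-[(1R)-4-methylcyclohex-3-en-1-yl]propan-2-ol | CC1=CC[C@@H](CC1)C(C)(C)O | starting material
2 | terpineol TBS ether, tert-butyldimethyl{2-[(1R)-4-methylcyclohex-3-en-1-yl]propan-2-yloxy}silane | CC1=CC[C@@H](CC1)C(C)(C)O[Si](C)(C)C(C)(C)C | intermediate
3 | secondary ozonide of 2, (4R)-1-methyl-4-[2-(TBSO)propan-2-yl]-7,8,9-trioxabicyclo[4.2.1]nonane, bridgehead isomers (formed in the flask) | CC12CC[C@@H](C(C)(C)O[Si](C)(C)C(C)(C)C)CC(OO1)O2 | intermediate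
4 | keto aldehyde, (3R)-3-[2-(TBSO)propan-2-yl]-6-oxoheptanal | CC(=O)CC[C@@H](C(C)(C)O[Si](C)(C)C(C)(C)C)CC=O | intermediate
5 | ethyl 2-[bis(2,2,2-trifluoroethoxy)phosphoryl]propanoate | CCOC(=O)C(C)P(=O)(OCC(F)(F)F)OCC(F)(F)F | starting material
6 | keto (Z)-enoate, ethyl (2Z,5R)-5-[2-(TBSO)propan-2-yl]-2-methyl-8-oxonon-2-enoate | CC(=O)CC[C@@H](C(C)(C)O[Si](C)(C)C(C)(C)C)C/C=C(/C)C(=O)OCC | intermediate
7 | diol, (2Z,5R)-5-[2-(TBSO)propan-2-yl]-2-methylnon-2-ene-1,8-diol, both C8 epimers | CC(O)CC[C@@H](C(C)(C)O[Si](C)(C)C(C)(C)C)C/C=C(/C)CO | intermediate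
8 | C10 silyl ether alcohol, (5R,7Z)-9-(TBSO)-5-[2-(TBSO)propan-2-yl]-8-methylnon-7-en-2-ol, both C2 epimers | CC(O)CC[C@@H](C(C)(C)O[Si](C)(C)C(C)(C)C)C/C=C(/C)CO[Si](C)(C)C(C)(C)C | intermediate
9 | methyl ketone, (5R,7Z)-9-(TBSO)-5-[2-(TBSO)propan-2-yl]-8-methylnon-7-en-2-one | CC(=O)CC[C@@H](C(C)(C)O[Si](C)(C)C(C)(C)C)C/C=C(/C)CO[Si](C)(C)C(C)(C)C | intermediate
10 | enol diethyl phosphate, diethyl (5R,7Z)-9-(TBSO)-5-[2-(TBSO)propan-2-yl]-8-methylnona-1,7-dien-2-yl phosphate (formed in the flask) | C=C(OP(=O)(OCC)OCC)CC[C@@H](C(C)(C)O[Si](C)(C)C(C)(C)C)C/C=C(/C)CO[Si](C)(C)C(C)(C)C | intermediate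
11 | terminal alkyne, (5R,7Z)-9-(TBSO)-5-[2-(TBSO)propan-2-yl]-8-methylnon-7-en-1-yne | C#CCC[C@@H](C(C)(C)O[Si](C)(C)C(C)(C)C)C/C=C(/C)CO[Si](C)(C)C(C)(C)C | intermediate
12 | alkenyldimethylalane, dimethyl[(1E,5R,7Z)-9-(TBSO)-5-[2-(TBSO)propan-2-yl]-2,8-dimethylnona-1,7-dien-1-yl]alumane (formed in the flask) | C[Al](C)/C=C(\C)CC[C@@H](C(C)(C)O[Si](C)(C)C(C)(C)C)C/C=C(/C)CO[Si](C)(C)C(C)(C)C | intermediate
13 | (E)-alkenyl iodide, (1E,5R,7Z)-9-(TBSO)-1-iodo-2,8-dimethyl-5-[2-(TBSO)propan-2-yl]nona-1,7-diene | I/C=C(\C)CC[C@@H](C(C)(C)O[Si](C)(C)C(C)(C)C)C/C=C(/C)CO[Si](C)(C)C(C)(C)C | intermediate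
14 | (R)-citramalic acid, (2R)-2-hydroxy-2-methylbutanedioic acid | OC(=O)[C@@](O)(C)CC(=O)O | starting material
15 | dioxolanone acid, 2-[(4R)-2,2,4-trimethyl-5-oxo-1,3-dioxolan-4-yl]acetic acid | O=C1OC(C)(C)O[C@]1(C)CC(=O)O | intermediate
16 | acid chloride, 2-[(4R)-2,2,4-trimethyl-5-oxo-1,3-dioxolan-4-yl]acetyl chloride (formed in the flask) | O=C1OC(C)(C)O[C@]1(C)CC(=O)Cl | intermediate
17 | alkenyllithium from 13, (1E,5R,7Z)-configured (formed in the flask) | [Li]/C=C(\C)CC[C@@H](C(C)(C)O[Si](C)(C)C(C)(C)C)C/C=C(/C)CO[Si](C)(C)C(C)(C)C | intermediate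
18 | alkenylzinc chloride from 13, (1E,5R,7Z)-configured (formed in the flask) | Cl[Zn]/C=C(\C)CC[C@@H](C(C)(C)O[Si](C)(C)C(C)(C)C)C/C=C(/C)CO[Si](C)(C)C(C)(C)C | intermediate
19 | enone, (5R)-5-[(3E,7R,9Z)-11-(TBSO)-7-[2-(TBSO)propan-2-yl]-4,10-dimethyl-2-oxoundeca-3,9-dien-1-yl]-2,2,5-trimethyl-1,3-dioxolan-4-one | O=C1OC(C)(C)O[C@]1(C)CC(=O)/C=C(\C)CC[C@@H](C(C)(C)O[Si](C)(C)C(C)(C)C)C/C=C(/C)CO[Si](C)(C)C(C)(C)C | intermediate
20 | (1R)-allylic alcohol, (5R)-5-[(2R,3E,7R,9Z)-11-(TBSO)-7-[2-(TBSO)propan-2-yl]-2-hydroxy-4,10-dimethylundeca-3,9-dien-1-yl]-2,2,5-trimethyl-1,3-dioxolan-4-one | O=C1OC(C)(C)O[C@]1(C)C[C@@H](O)/C=C(\C)CC[C@@H](C(C)(C)O[Si](C)(C)C(C)(C)C)C/C=C(/C)CO[Si](C)(C)C(C)(C)C | intermediate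
21 | dihydroxy Weinreb amide, (2R,4R,5E,9R,11Z)-13-(TBSO)-9-[2-(TBSO)propan-2-yl]-2,4-dihydroxy-N-methoxy-N,2,6,12-tetramethyltrideca-5,11-dienamide | CON(C)C(=O)[C@@](O)(C)C[C@@H](O)/C=C(\C)CC[C@@H](C(C)(C)O[Si](C)(C)C(C)(C)C)C/C=C(/C)CO[Si](C)(C)C(C)(C)C | intermediate
22 | acetonide Weinreb amide, (4R,6R)-6-[(1E,5R,7Z)-9-(TBSO)-5-[2-(TBSO)propan-2-yl]-2,8-dimethylnona-1,7-dien-1-yl]-N-methoxy-N,2,2,4-tetramethyl-1,3-dioxane-4-carboxamide | CON(C)C(=O)[C@@]1(C)C[C@H](/C=C(\C)CC[C@@H](C(C)(C)O[Si](C)(C)C(C)(C)C)C/C=C(/C)CO[Si](C)(C)C(C)(C)C)OC(C)(C)O1 | intermediate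
23 | acetonide methyl ketone, 1-[(4R,6R)-6-[(1E,5R,7Z)-9-(TBSO)-5-[2-(TBSO)propan-2-yl]-2,8-dimethylnona-1,7-dien-1-yl]-2,2,4-trimethyl-1,3-dioxan-4-yl]ethan-1-one | CC(=O)[C@@]1(C)C[C@H](/C=C(\C)CC[C@@H](C(C)(C)O[Si](C)(C)C(C)(C)C)C/C=C(/C)CO[Si](C)(C)C(C)(C)C)OC(C)(C)O1 | intermediate
24 | allylic alcohol, 1-[(4R,6R)-6-[(1E,5R,7Z)-9-hydroxy-5-[2-(TBSO)propan-2-yl]-2,8-dimethylnona-1,7-dien-1-yl]-2,2,4-trimethyl-1,3-dioxan-4-yl]ethan-1-one | CC(=O)[C@@]1(C)C[C@H](/C=C(\C)CC[C@@H](C(C)(C)O[Si](C)(C)C(C)(C)C)C/C=C(/C)CO)OC(C)(C)O1 | intermediate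
25 | (Z)-allylic bromide (cyclisation precursor), 1-[(4R,6R)-6-[(1E,5R,7Z)-9-bromo-5-[2-(TBSO)propan-2-yl]-2,8-dimethylnona-1,7-dien-1-yl]-2,2,4-trimethyl-1,3-dioxan-4-yl]ethan-1-one | CC(=O)[C@@]1(C)C[C@H](/C=C(\C)CC[C@@H](C(C)(C)O[Si](C)(C)C(C)(C)C)C/C=C(/C)CBr)OC(C)(C)O1 | intermediate
26 | potassium enolate of 25, C11=C12–OK (formed in the flask) | [K+].[O-]C(=C)[C@@]1(C)C[C@H](/C=C(\C)CC[C@@H](C(C)(C)O[Si](C)(C)C(C)(C)C)C/C=C(/C)CBr)OC(C)(C)O1 | intermediate
27 | macrocyclic ketone, (1R,5Z,8R,11E,13R)-8-[2-(TBSO)propan-2-yl]-1,5,11,15,15-pentamethyl-14,16-dioxabicyclo[11.3.1]heptadeca-5,11-dien-2-one | O=C1CC/C(C)=C\C[C@H](C(C)(C)O[Si](C)(C)C(C)(C)C)CC/C(C)=C/[C@H]2C[C@@]1(C)OC(C)(C)O2 | intermediate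
28 | (12R)-alcohol, (1R,2R,5Z,8R,11E,13R)-8-[2-(TBSO)propan-2-yl]-1,5,11,15,15-pentamethyl-14,16-dioxabicyclo[11.3.1]heptadeca-5,11-dien-2-ol | O[C@@H]1CC/C(C)=C\C[C@H](C(C)(C)O[Si](C)(C)C(C)(C)C)CC/C(C)=C/[C@H]2C[C@@]1(C)OC(C)(C)O2 | intermediate
29 | (12R)-mesylate, methanesulfonate of 28 | CS(=O)(=O)O[C@@H]1CC/C(C)=C\C[C@H](C(C)(C)O[Si](C)(C)C(C)(C)C)CC/C(C)=C/[C@H]2C[C@@]1(C)OC(C)(C)O2 | intermediate
30 | triol mesylate (target numbering), (1R,2E,6R,8Z,12R,13R)-1,13-dihydroxy-6-(2-hydroxypropan-2-yl)-3,9,13-trimethylcyclotetradeca-2,8-dien-12-yl methanesulfonate | CS(=O)(=O)O[C@@H]1CC/C(C)=C\C[C@H](C(C)(C)O)CC/C(C)=C/[C@H](O)C[C@@]1(C)O | intermediate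
31 | C1 acetate (target numbering), (1R,2E,6R,8Z,12R,13R)-13-hydroxy-6-(2-hydroxypropan-2-yl)-3,9,13-trimethyl-12-(methylsulfonyloxy)cyclotetradeca-2,8-dien-1-yl acetate | CS(=O)(=O)O[C@@H]1CC/C(C)=C\C[C@H](C(C)(C)O)CC/C(C)=C/[C@H](OC(C)=O)C[C@@]1(C)O | intermediate
32 | CNP0254503.2 (target numbering), (1R,2E,6R,8Z,12S,13R)-12,13-epoxy-6-(2-hydroxypropan-2-yl)-3,9,13-trimethylcyclotetradeca-2,8-dien-1-yl acetate | CC(=O)O[C@H]1/C=C(\C)CC[C@@H](C(C)(C)O)C/C=C(/C)CC[C@@H]2O[C@]2(C)C1 | target

**Total step count:** 22 steps.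
**Longest linear sequence:** 21 steps (steps 1–8 and 10–22, from 1 to 32); step 9 is the only step off this line.

**Steps most likely to fail**

1. Step 17. Intermolecular alkylation (oligomerisation), O-alkylation of the enolate or base-induced 1,4-elimination of HBr may outrun the ring closure. The fallback sets out from acetonide Weinreb amide 22 and comes back at macrocyclic ketone 27, forming the same C10–C11 bond with a doubly stabilised carbanion under mild base. Addition of PhSO2CH2Li to 22 gives β-keto sulfone F1; HF·pyridine frees allylic alcohol F2; CBr4/PPh3 gives bromide F3; Cs2CO3 in DMF at high dilution closes the ring to macrocyclic keto sulfone F4 (both C11 epimers); SmI2 in THF/MeOH removes the sulfonyl group to give 27.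

2. Step 18. The conformation of the bridged macrocycle may expose the wrong face of the C12 carbonyl and override the catalyst, giving poor facial selectivity or the 12S carbinol. The fallback sets out from ketone 27 and comes back at alcohol 28, replacing stereoselective reduction by separation and recycling. Reduction without reagent control (NaBH4, CeCl3·7H2O, MeOH) gives both epimers; chromatography separates 28 from (12S)-alcohol F5; F5 is returned to 27 with Dess–Martin periodinane and reduced again.

3. Step 22. Acyl transfer from the C1 oxygen to the C13 alkoxide may precede ring closure, after which the freed C1 alkoxide can attack C12 (oxolane formation) or the acetate can be lost. The fallback sets out from triol mesylate 30 and comes back at target 32, introducing the acetate only after the oxirane exists. Selective silylation of the secondary hydroxyl (Et3SiCl, imidazole) gives C1 triethylsilyl ether F6; K2CO3 in MeOH closes the oxirane to silylated epoxide F7; Bu4NF buffered with AcOH gives epoxy diol F8; acetylation as in step 21 gives 32.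

**Further compounds**

F1 | step 17 | β-keto sulfone, 1-[(4R,6R)-6-[(1E,5R,7Z)-9-(TBSO)-5-[2-(TBSO)propan-2-yl]-2,8-dimethylnona-1,7-dien-1-yl]-2,2,4-trimethyl-1,3-dioxan-4-yl]-2-(phenylsulfonyl)ethan-1-one | O=S(=O)(CC(=O)[C@@]1(C)C[C@H](/C=C(\C)CC[C@@H](C(C)(C)O[Si](C)(C)C(C)(C)C)C/C=C(/C)CO[Si](C)(C)C(C)(C)C)OC(C)(C)O1)c1ccccc1
F2 | step 17 | allylic alcohol, C10 hydroxy analogue of F1 | O=S(=O)(CC(=O)[C@@]1(C)C[C@H](/C=C(\C)CC[C@@H](C(C)(C)O[Si](C)(C)C(C)(C)C)C/C=C(/C)CO)OC(C)(C)O1)c1ccccc1
F3 | step 17 | bromide, C10 bromo analogue of F1 | O=S(=O)(CC(=O)[C@@]1(C)C[C@H](/C=C(\C)CC[C@@H](C(C)(C)O[Si](C)(C)C(C)(C)C)C/C=C(/C)CBr)OC(C)(C)O1)c1ccccc1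
F4 | step 17 | macrocyclic keto sulfone, 27 bearing PhSO2 at C11 (ring position 3), both C11 epimers | O=C1C(S(=O)(=O)c3ccccc3)C/C(C)=C\C[C@H](C(C)(C)O[Si](C)(C)C(C)(C)C)CC/C(C)=C/[C@H]2C[C@@]1(C)OC(C)(C)O2
F5 | step 18 | (12S)-alcohol, C12 epimer of 28 | O[C@H]1CC/C(C)=C\C[C@H](C(C)(C)O[Si](C)(C)C(C)(C)C)CC/C(C)=C/[C@H]2C[C@@]1(C)OC(C)(C)O2
F6 | step 22 | C1 triethylsilyl ether of 30 | CS(=O)(=O)O[C@@H]1CC/C(C)=C\C[C@H](C(C)(C)O)CC/C(C)=C/[C@H](O[Si](CC)(CC)CC)C[C@@]1(C)O
F7 | step 22 | silylated epoxide, C1 triethylsilyl ether of the deacetyl target | CC[Si](CC)(CC)O[C@H]1/C=C(\C)CC[C@@H](C(C)(C)O)C/C=C(/C)CC[C@@H]2O[C@]2(C)C1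
F8 | step 22 | epoxy diol, deacetyl target | O[C@H]1/C=C(\C)CC[C@@H](C(C)(C)O)C/C=C(/C)CC[C@@H]2O[C@]2(C)C1
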